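The constants were drawn at random within sensible limits; no experiment stands behind them.

A small charge of initiator has to carry a much larger amount of free monomer into chains, and protic impurity eats the same free monomer.

free monomer 1.0 M; protic impurity 0.300 M; initiator 50 mM; time 2.5 d

1. whether the average number of monomer units in a chain (chains begun, living or dead) reaches 6.0 by 2.5 d (no / yes)
2. average number of monomer units in a chain (chains begun, living or dead) at 2.5 d

- the average divides the monomer in chains by the number of chains begun, living and dead together
- run time (flask): 2.5 d

    protic impurity + free monomer → quenched substrate (k1 = 0.019 M⁻¹ h⁻¹)
    monomer in chains + living end → free monomer + living end, rate k2*[living end] as long as [monomer in chains] is above zero (k2 = 0.36 h⁻¹)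
    initiator → spent initiator (k3 = 0.15 h⁻¹)
    free monomer + living end → monomer in chains + living end, rate k4*[living end]*[free monomer] (k4 = 0.99 M⁻¹ h⁻¹)
    free monomer + initiator → living end + monomer in chains (k5 = 1.2 M⁻¹ h⁻¹)

Start with the number of chains. Initiator has two exits: free monomer, taken at its charge, captures it at 1.20 h⁻¹, and it decays to spent initiator at 0.15 h⁻¹. So a share of 88.9% begins chains:

chains begun = 0.0444 M

Now draw the length curve. At the start, each chain gains 0.630 h⁻¹, which is addition less unzipping. Addition slows as free monomer falls, and the two balance at the ceiling, the equilibrium monomer concentration:

ceiling = k2/k4 = 0.364 M

The excess of free monomer over the ceiling shrinks to 0.5 of itself every 15.8 h. Leaving the impurity aside for the moment, my reckoned length runs up from 1 towards the level: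

level = (free monomer charged − ceiling)/chains = 14.3

The curve crosses 6.0 at about 10.7 h. By 2.5 d, my curve puts free monomer at 0.406 M. Following that curve, the impurity has quenched 0.144 M, which I take out of the chains:

length at the end = (free monomer charged − free monomer left − quenched)/chains = 10.1

So my answer is yes. The forecast also says yes but gives 11.2, higher than my figure, and it starts from this: “Nearly all the initiator is captured by monomer within a few hours”.

The flask reaches the length at 0.508 d and stands at 11.1 at 2.5 d, so the answer is yes.

At 2.50 d, free monomer stands at 37.2% of its charge, lower than the 0.406 M I reckoned. Use the ceiling again on this flask left for 25.0 d, when protic impurity is down to 1.38% of its charge. Take free monomer at 0.364 M and the impurity's full 0.300 M as quenched, and the length should fall to 7.57. The flask then holds free monomer at 36.3% of its charge and monomer in chains at 34.1%, a length of 7.71.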